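**Retrosynthetic overview**
- Ligraminol C ⇒ acetylation and desilylation of a benzylic silyl ether; the (Z)-propenyl group ⇒ stereoretentive Suzuki coupling of an aryl bromide with (Z)-prop-1-enylboronic acid.
- C9 methyl ⇒ CH2OTs → CH3 hydride displacement on the primary alcohol obtained by reductive removal of an oxazolidinone auxiliary.
- Key C7–C8 bond ⇒ Evans syn aldol between the boron enolate of an N-(aryloxyacetyl)-(S)-4-benzyloxazolidinone and 3,4-dimethoxybenzaldehyde; this sets both stereocentres.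
- Imide ⇒ 4-bromo-2-methoxyphenol + ethyl bromoacetate + (S)-4-benzyl-2-oxazolidinone.
- No ring is built: both benzene rings are bought.

Assumption: lignan numbering is used (C7 = benzylic acetoxy carbon, C8 = aryloxy carbon, C9 = methyl); the SMILES reads as (7R,8R) with a Z propenyl group.

**Route**

Step 1
Reactants: 1 4-bromo-2-methoxyphenol; 2 ethyl bromoacetate
Product: 3 ethyl (4-bromo-2-methoxyphenoxy)acetate
Conditions: K2CO3 (1.5 equiv), acetone, reflux
Reagents that add atoms: none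
Why: Williamson ether synthesis; the phenoxide displaces the activated primary bromide by SN2 and no stereocentre is involved.

Step 2
Reactants: 3 ethyl (4-bromo-2-methoxyphenoxy)acetate
Product: 5 (4-bromo-2-methoxyphenoxy)acetic acid, via lithium carboxylate 4 (not isolated)
Conditions: LiOH·H2O (2 equiv), THF/H2O 3:1, rt; then 1 M HCl to pH 2
Reagents that add atoms: lithium hydroxide, [Li+].[OH-] (its oxygen becomes the acid OH; its lithium stands in 4 only)
Why: Ester saponification; the aryl bromide and aryl ethers are inert to aqueous hydroxide at room temperature.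

Step 3
Reactants: 5 (4-bromo-2-methoxyphenoxy)acetic acid; 6 (S)-4-benzyl-1,3-oxazolidin-2-one
Product: 8 (4S)-4-benzyl-3-[(4-bromo-2-methoxyphenoxy)acetyl]-1,3-oxazolidin-2-one, via mixed pivalic anhydride 7 (not isolated)
Conditions: PivCl (1.05 equiv), Et3N (2.5 equiv), THF, −20 °C; then LiCl (1.1 equiv), 6, −20 °C → rt
Reagents that add atoms: pivaloyl chloride, CC(C)(C)C(Cl)=O (its acyl group stands in 7 only and leaves again as pivalate)
Why: N-acylation through a mixed anhydride; the oxazolidinone attacks the unhindered aryloxyacetyl carbonyl and not the pivaloyl one, and the auxiliary stereocentre is untouched.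

Step 4
Reactants: 8 (4S)-4-benzyl-3-[(4-bromo-2-methoxyphenoxy)acetyl]-1,3-oxazolidin-2-one; 9 3,4-dimethoxybenzaldehyde
Product: 12 (4S)-4-benzyl-3-[(2S,3R)-2-(4-bromo-2-methoxyphenoxy)-3-(3,4-dimethoxyphenyl)-3-hydroxypropanoyl]-1,3-oxazolidin-2-one, via Z-boron enolate 10 (not isolated), via boron aldolate 11 (not isolated)
Conditions: Bu2BOTf (1.2 equiv), Et3N (1.4 equiv), CH2Cl2, 0 °C then −78 °C; 9 (1.2 equiv), −78 → 0 °C; then pH 7 phosphate buffer, MeOH, 30% H2O2, 0 °C
Reagents that add atoms: dibutylboron triflate, CCCCB(CCCC)OS(=O)(=O)C(F)(F)F (its Bu2B group stands in 10 and 11 only; 12 holds no reagent atoms)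
Why: Evans syn aldol; the Z-boron enolate reacts through a closed Zimmerman–Traxler chair on the enolate face away from the benzyl group, giving the 2,3-syn (2S,3R) adduct that carries both target stereocentres (C8 and C7).

Step 5
Reactants: 12 the aldol adduct
Product: 13 (4S)-4-benzyl-3-[(2S,3R)-2-(4-bromo-2-methoxyphenoxy)-3-(tert-butyldimethylsilyloxy)-3-(3,4-dimethoxyphenyl)propanoyl]-1,3-oxazolidin-2-one
Conditions: TBSOTf (1.3 equiv), 2,6-lutidine (2 equiv), CH2Cl2, 0 °C
Reagents that add atoms: tert-butyldimethylsilyl triflate, CC(C)(C)[Si](C)(C)OS(=O)(=O)C(F)(F)F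
Why: Silyl ether formation under non-nucleophilic, weakly basic conditions avoids retro-aldol and masks the benzylic hydroxyl so it cannot close an oxetane during the later deoxygenation.

Step 6
Reactants: 13 the silyl-protected imide
Product: 14 (2R,3R)-2-(4-bromo-2-methoxyphenoxy)-3-(tert-butyldimethylsilyloxy)-3-(3,4-dimethoxyphenyl)propan-1-ol
Conditions: LiBH4 (2 equiv), MeOH (2 equiv), THF, 0 °C → rt; then H2O
Reagents that add atoms: none
Why: Reductive cleavage of the N-acyl oxazolidinone; hydride attacks the exocyclic carbonyl and reduces it to the primary alcohol without epimerising C8, and the auxiliary is recovered (the descriptor at C8 changes only through priorities).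

Step 7
Reactants: 14 the primary alcohol
Product: 15 (2R,3R)-2-(4-bromo-2-methoxyphenoxy)-3-(tert-butyldimethylsilyloxy)-3-(3,4-dimethoxyphenyl)propyl 4-methylbenzenesulfonate
Conditions: TsCl (1.5 equiv), Et3N (2.5 equiv), DMAP (0.1 equiv), CH2Cl2, 0 °C → rt
Reagents that add atoms: 4-toluenesulfonyl chloride, Cc1ccc(cc1)S(Cl)(=O)=O
Why: DMAP-catalysed sulfonylation of the only free hydroxyl, which is primary and unhindered enough to react cleanly.

Step 8
Reactants: 15 the tosylate
Product: 16 {[(1R,2R)-2-(4-bromo-2-methoxyphenoxy)-1-(3,4-dimethoxyphenyl)propyl]oxy}(tert-butyl)dimethylsilane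
Conditions: LiBHEt3 (3 equiv, 1 M in THF), THF, 0 °C → rt; then H2O
Reagents that add atoms: none
Why: SN2 hydride displacement of a primary tosylate by the strongly nucleophilic triethylborohydride turns C9 into the methyl group; the aryl bromide, silyl ether and both stereocentres are untouched at or below room temperature.

Step 9
Reactants: 16 the aryl bromide; 17 (Z)-prop-1-en-1-ylboronic acid
Product: 18 tert-butyl{[(1R,2R)-1-(3,4-dimethoxyphenyl)-2-{2-methoxy-4-[(Z)-prop-1-en-1-yl]phenoxy}propyl]oxy}dimethylsilane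
Conditions: 17 (1.5 equiv), Pd(dppf)Cl2·CH2Cl2 (5 mol %), K2CO3 (3 equiv), degassed 1,4-dioxane/H2O 4:1, 80 °C
Reagents that add atoms: none
Why: Suzuki–Miyaura cross-coupling; transmetalation and reductive elimination retain the alkene geometry, so the Z-propenyl group is transferred intact, and the silyl ether tolerates aqueous carbonate.

Step 10
Reactants: 18 the Z-propenyl silyl ether
Product: 19 (1R,2R)-1-(3,4-dimethoxyphenyl)-2-{2-methoxy-4-[(Z)-prop-1-en-1-yl]phenoxy}propan-1-ol
Conditions: Bu4NF (1.5 equiv), THF, 0 °C → rt; then H2O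
Reagents that add atoms: none
Why: Fluoride-mediated desilylation, driven by the strong Si–F bond, is neutral enough to leave the acid-sensitive Z-styrene and the benzylic stereocentre unchanged.

Step 11
Reactants: 19 the benzylic alcohol
Product: 20 Ligraminol C
Conditions: Ac2O (2 equiv), pyridine, DMAP (0.1 equiv), CH2Cl2, 0 °C → rt
Reagents that add atoms: acetic anhydride, CC(=O)OC(C)=O
Why: DMAP-catalysed acetylation occurs at oxygen, so C7 keeps its R configuration and the Z alkene is not exposed to acid or heat.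

**Compound list**

1 | 4-bromo-2-methoxyphenol | COc1cc(Br)ccc1O | starting material
2 | ethyl bromoacetate | CCOC(=O)CBr | starting material
3 | ethyl (4-bromo-2-methoxyphenoxy)acetate | CCOC(=O)COc1ccc(Br)cc1OC | intermediate
4 | lithium (4-bromo-2-methoxyphenoxy)acetate | [Li+].[O-]C(=O)COc1ccc(Br)cc1OC | intermediate (not isolated)
5 | (4-bromo-2-methoxyphenoxy)acetic acid | OC(=O)COc1ccc(Br)cc1OC | intermediate
6 | (S)-4-benzyl-1,3-oxazolidin-2-one | O=C1N[C@@H](Cc2ccccc2)CO1 | starting material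
7 | (4-bromo-2-methoxyphenoxy)acetic pivalic anhydride | CC(C)(C)C(=O)OC(=O)COc1ccc(Br)cc1OC | intermediate (not isolated)
8 | (4S)-4-benzyl-3-[(4-bromo-2-methoxyphenoxy)acetyl]-1,3-oxazolidin-2-one | O=C(COc1ccc(Br)cc1OC)N2[C@@H](Cc3ccccc3)COC2=O | intermediate
9 | 3,4-dimethoxybenzaldehyde (veratraldehyde) | COc1ccc(C=O)cc1OC | starting material
10 | dibutylboron (Z)-enolate of 8 | CCCCB(CCCC)O/C(=C\Oc1ccc(Br)cc1OC)N2[C@@H](Cc3ccccc3)COC2=O | intermediate (not isolated)
11 | O-dibutylboryl aldolate of 12 | COc1cc(Br)ccc1O[C@H](C(=O)N2[C@@H](Cc3ccccc3)COC2=O)[C@H](OB(CCCC)CCCC)c4ccc(OC)c(OC)c4 | intermediate (not isolated)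
12 | (4S)-4-benzyl-3-[(2S,3R)-2-(4-bromo-2-methoxyphenoxy)-3-(3,4-dimethoxyphenyl)-3-hydroxypropanoyl]-1,3-oxazolidin-2-one | COc1cc(Br)ccc1O[C@H](C(=O)N2[C@@H](Cc3ccccc3)COC2=O)[C@H](O)c4ccc(OC)c(OC)c4 | intermediate
13 | (4S)-4-benzyl-3-[(2S,3R)-2-(4-bromo-2-methoxyphenoxy)-3-(tert-butyldimethylsilyloxy)-3-(3,4-dimethoxyphenyl)propanoyl]-1,3-oxazolidin-2-one | COc1cc(Br)ccc1O[C@H](C(=O)N2[C@@H](Cc3ccccc3)COC2=O)[C@H](O[Si](C)(C)C(C)(C)C)c4ccc(OC)c(OC)c4 | intermediate
14 | (2R,3R)-2-(4-bromo-2-methoxyphenoxy)-3-(tert-butyldimethylsilyloxy)-3-(3,4-dimethoxyphenyl)propan-1-ol | COc1cc(Br)ccc1O[C@H](CO)[C@H](O[Si](C)(C)C(C)(C)C)c2ccc(OC)c(OC)c2 | intermediate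
15 | (2R,3R)-2-(4-bromo-2-methoxyphenoxy)-3-(tert-butyldimethylsilyloxy)-3-(3,4-dimethoxyphenyl)propyl 4-methylbenzenesulfonate | COc1cc(Br)ccc1O[C@H](COS(=O)(=O)c2ccc(C)cc2)[C@H](O[Si](C)(C)C(C)(C)C)c3ccc(OC)c(OC)c3 | intermediate
16 | {[(1R,2R)-2-(4-bromo-2-methoxyphenoxy)-1-(3,4-dimethoxyphenyl)propyl]oxy}(tert-butyl)dimethylsilane | COc1cc(Br)ccc1O[C@H](C)[C@H](O[Si](C)(C)C(C)(C)C)c2ccc(OC)c(OC)c2 | intermediate
17 | (Z)-prop-1-en-1-ylboronic acid (cis-1-propenylboronic acid) | C/C=C\B(O)O | starting material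
18 | tert-butyl{[(1R,2R)-1-(3,4-dimethoxyphenyl)-2-{2-methoxy-4-[(Z)-prop-1-en-1-yl]phenoxy}propyl]oxy}dimethylsilane | C/C=C\c1ccc(O[C@H](C)[C@H](O[Si](C)(C)C(C)(C)C)c2ccc(OC)c(OC)c2)c(OC)c1 | intermediate
19 | (1R,2R)-1-(3,4-dimethoxyphenyl)-2-{2-methoxy-4-[(Z)-prop-1-en-1-yl]phenoxy}propan-1-ol | C/C=C\c1ccc(O[C@H](C)[C@H](O)c2ccc(OC)c(OC)c2)c(OC)c1 | intermediate
20 | Ligraminol C, (1R,2R)-1-(3,4-dimethoxyphenyl)-2-{2-methoxy-4-[(Z)-prop-1-en-1-yl]phenoxy}propyl acetate | C/C=C\c1ccc(O[C@H](C)[C@H](OC(C)=O)c2ccc(OC)c(OC)c2)c(OC)c1 | target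

**Totals and fallbacks**

Total step count: 11. Longest linear sequence: 11 steps (1 → 20).

Three steps most likely to fail:

Step 4 (aldol; risk: the aryloxy oxygen perturbs the boron enolate and lowers the syn selectivity, or the electron-rich aldehyde reacts sluggishly). The fallback sets out from acid 5 and comes back at alcohol 14. Acid 5 is coupled with (S)-4-benzyl-1,3-thiazolidine-2-thione (DCC, DMAP cat., CH2Cl2) to give the N-acyl thiazolidinethione F1. Its titanium enolate (TiCl4 1.05 equiv, i-Pr2NEt 1.1 equiv, N-methylpyrrolidinone 1 equiv, CH2Cl2, −78 → 0 °C) adds to aldehyde 9 in the Evans-syn sense to give the syn aldol adduct F2, which is purified as a yellow, easily chromatographed solid. Silylation (TBSOTf, 2,6-lutidine) gives the silyl ether F3, and NaBH4 in THF/EtOH at 0 °C removes the thione auxiliary to give 14.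

Step 8 (hydride displacement; risk: slow SN2 at a β-branched, β-oxygenated primary carbon, with elimination or aryl bromide reduction on forcing). The fallback sets out from alcohol 14 and comes back at 16. Appel iodination (PPh3, I2, imidazole, CH2Cl2, 0 °C → rt) gives the primary iodide F4. Radical-chain reduction with Bu3SnH (1.1 equiv) and AIBN in toluene at 80 °C then replaces iodine by hydrogen; the alkyl iodide reacts far faster than the aryl bromide, so 16 is obtained.

Step 9 (Suzuki coupling; risk: protodeboronation of the alkenylboronic acid or partial Z → E erosion). The fallback sets out from aryl bromide 16 and comes back at 18. Stille coupling with tributyl(prop-1-yn-1-yl)stannane (Pd(PPh3)4, toluene, 100 °C) gives the aryl propyne F5. Semi-hydrogenation (H2 1 atm, Pd/CaCO3 poisoned with Pb(OAc)2, quinoline, EtOAc, rt) delivers the Z alkene 18 by syn addition of hydrogen.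

**Further compounds**

F1 | step 4 | (4S)-4-benzyl-3-[(4-bromo-2-methoxyphenoxy)acetyl]-1,3-thiazolidine-2-thione | COc1cc(Br)ccc1OCC(=O)N2[C@@H](Cc3ccccc3)CSC2=S
F2 | step 4 | (4S)-4-benzyl-3-[(2S,3R)-2-(4-bromo-2-methoxyphenoxy)-3-(3,4-dimethoxyphenyl)-3-hydroxypropanoyl]-1,3-thiazolidine-2-thione | COc1cc(Br)ccc1O[C@H](C(=O)N2[C@@H](Cc3ccccc3)CSC2=S)[C@H](O)c4ccc(OC)c(OC)c4
F3 | step 4 | (4S)-4-benzyl-3-[(2S,3R)-2-(4-bromo-2-methoxyphenoxy)-3-(tert-butyldimethylsilyloxy)-3-(3,4-dimethoxyphenyl)propanoyl]-1,3-thiazolidine-2-thione | COc1cc(Br)ccc1O[C@H](C(=O)N2[C@@H](Cc3ccccc3)CSC2=S)[C@H](O[Si](C)(C)C(C)(C)C)c4ccc(OC)c(OC)c4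
F4 | step 8 | tert-butyl{[(1R,2S)-2-(4-bromo-2-methoxyphenoxy)-1-(3,4-dimethoxyphenyl)-3-iodopropyl]oxy}dimethylsilane | COc1cc(Br)ccc1O[C@H](CI)[C@H](O[Si](C)(C)C(C)(C)C)c2ccc(OC)c(OC)c2
F5 | step 9 | tert-butyl{[(1R,2R)-1-(3,4-dimethoxyphenyl)-2-[2-methoxy-4-(prop-1-yn-1-yl)phenoxy]propyl]oxy}dimethylsilane | CC#Cc1ccc(O[C@H](C)[C@H](O[Si](C)(C)C(C)(C)C)c2ccc(OC)c(OC)c2)c(OC)c1
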